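4 questions stand here, each about the share of target among target, other capture product and side product.

the same everywhere: substrate 0.026 M

| run | first nucleophile | second nucleophile | temperature | remark | time |
|---|---|---|---|---|---|
| cedar | 0.026 M | 0.047 M | 55 °C | run made earlier |  |
| violet | 0.0260 M | 0.0312 M | 55 °C |  | 25 h |
| amber | 0.0260 M | 0.0312 M | 40 °C |  | 25 h |
| green | 0.0260 M | 0.0312 M | 70 °C |  | 25 h |

- cedar (time / h: target / %, other capture product / %, side product / %): 0.200: 2, 0, 1; 0.500: 2, 6, 1; 1.00: 1, 11, 0; 2.50: 4, 17, 2

(readings scatter by 1.5 percentage points)

- percentages count the substrate that a species holds: one side product counts as two
- the earlier runs do not show what temperature does; that part of a forecast is a guess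

- the best flask by share of target in all that became target or other capture product or side product; "all alike" if 1.5 percentage points covers them all (violet / amber / green / all alike)
- share of target in all that became target or other capture product or side product, violet
- share of target in all that became target or other capture product or side product, amber
- share of target in all that became target or other capture product or side product, green

A bench rule first: we assume the two nucleophiles compete for the same thing, so their products form in the ratio of their concentrations times a constant. We read that constant from the 4 cedar readings pooled, since the target readings run from 1 % to 4 % against a scatter of 1.5 percentage points: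

S = (other capture product / target) / (c(second nucleophile) / c(first nucleophile))

S = (34.0 % / 9.00 %) / 1.81 = 2.09

This S is our selectivity factor: other capture product per target at equal concentrations of the two nucleophiles. It is a reading, and each target reading in it carries a scatter of 1.5 points. With the charges of violet the rule gives:

share = 1 / (1 + S · c(second nucleophile) / c(first nucleophile)) = 28.5 %

That treats both nucleophiles as constant, the pseudo-first-order picture, and violet breaks it: second nucleophile to substrate is 1.20, no real excess. Cedar's readings at 2.50 h put 23.0 % of its substrate in products. If violet kept that pace, taken as first-order, 25 h is 3.77 half-lives, leaving 7.33 %, and we reckon violet as if that remainder had reacted too. Split this way, it takes 59.6 % of the second nucleophile but 28.5 % of the first, and the concentration ratio slides from 1.20 to 0.679. With the mean ratio: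

share = 1 / (1 + S · 0.939) = 33.8 %

The runs show nothing of temperature, so we guess: S kept, amber less far along and nearer 28.5 %, green nearer 33.8 % and so above amber.

The forecast stands lower than our violet figure: violet 18 % (9 % to 31 %), amber 16 %, green 20 %, with “a weak preference for green”.

Violet gives 31.2 %, amber 25.6 % and green 34.4 %, so green is best. Violet lands above 28.5 % and below 33.8 %, with 9.70 % of its substrate left at 25.0 h. At that time violet holds 71.9 % of the first nucleophile and 49.3 % of the second, each of its own charge, so S puts the rate to other capture product over the rate to target at 1.72. Violet's computed ratio of these rates at that time is 1.8.

    substrate ⇌ intermediate (K = 0.0920, k = 0.0230 /h, Ea = 101 kJ/mol, ΔH = −69.0 kJ/mol)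
    first nucleophile + intermediate → target (k = 50.0 /M/h, Ea = 70.0 kJ/mol)
    second nucleophile + intermediate → other capture product (k = 130 /M/h, Ea = 59.0 kJ/mol)
    substrate + intermediate → side product (k = 1.60 /M/h, Ea = 79.0 kJ/mol)
    (constants at 40 °C)

A neighbour of violet is charged with 0.12 M of second nucleophile. For this neighbour S gives 9.39 % from the charges, and by that split the substrate takes 19.6 % of the second nucleophile, less than the 59.6 % we reckoned for violet. The neighbour's computed share is 9.60 %.

(The runs were computed on assumed constants, and the scatter is random.)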